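Readings and results are simulated on assumed constants; the scatter is artificial.

Count turnovers of the drain, not minutes.

| setting | birch | ash | flask |
|---|---|---|---|
| substrate | 0.66 M | 0.66 M | 0.66 M |
| reagent in the second phase | 1.32 M | 0.88 M | 1.32 M |
| remark | the very flask that is asked about, followed so far | run made earlier |  |
| time |  |  | 2.0 h |
| volume of the second phase over the first |  |  | 1.0 |

| run | time / min | product / % | substrate / % |
|---|---|---|---|
| birch | 1.50 | 4.7 | 73.4 |
| birch | 2.50 | 6.5 | 63.3 |
| birch | 4.00 | 11.5 | 49.7 |
| birch | 6.00 | 14.0 | 36.7 |
| birch | 10.0 | 19.8 | 25.1 |
| birch | 15.0 | 18.7 | 21.6 |
| birch | 20.0 | 18.2 | 16.3 |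
| ash | 12.0 | 13.1 | 25.5 |
| ash | 25.0 | 14.6 | 15.6 |
| ash | 40.0 | 9.9 | 10.8 |
| ash | 50.0 | 9.1 | 10.4 |
| ash | 60.0 | 8.6 | 9.4 |
| ash | 80.0 | 6.0 | 6.3 |

(readings scatter by 1 percentage point)

- in the second phase: reagent in the second phase; everything else is in the first
- charges count per volume of the first phase; a concentration in a rate is the amount of a species over the volume of its own phase; every rate counts per litre of the first phase
- the earlier runs hold the two phases in the same ratio of volumes as the flask asked about

- noon: doubling the transfer coefficient of the reagent in the second phase, all else as stated
- dawn: doubling the amount of reagent in the second phase, all else as stated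

- how much product there is at 2.0 h, in percent of the substrate charged
- the change that raises the amount of product at 2.0 h, in percent of the substrate charged most ("none" if none brings more than 2 percentage points) (noon / dawn / none)
- amount of product at 2.0 h, in percent of the substrate charged, after noon

In the late ash readings product and substrate fell together at a nearly steady ratio, so for birch too I followed the pool S, their sum as a fraction of the charge. I took the pool to lose at a second-order rate, a times the square of the substrate fraction. The first birch reading gave a = 0.199 min⁻¹, and the first ash reading, with less reagent, gave 0.201 min⁻¹. The last birch reading gave a product-to-substrate ratio Q of 1.12, which I assumed as a quasi-equilibrium, though the birch ratio had still been climbing over the last readings. So I counted pool turnovers, n = at divided by the square of one plus Q; S is then the reciprocal of one plus n, and product is the share Q/(1+Q) of S. For birch at 2.0 h, n = 5.33, so I reckoned 8.34% product.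

Turned round, "none" needed dawn to gain under 2 percentage points. From ash to birch, the reagent charge rose by a factor of 1.50, and the last-reading Q rose by 1.17. Repeating that lift alone put Q at 1.31 and product at 10.4%, a gain of 2 points, barely above the margin, and dawn multiplies the charge by 2. I chose dawn. Neither run varied the transfer coefficient, so for noon I kept 8.34% as a plain guess.

The forecast gave 3%, none and 2% after noon: “More reagent or faster transfer should only speed the drain”.

    substrate + reagent in the reaction phase ⇌ product (K = 3.10 M⁻¹, k = 0.00240 M⁻¹ s⁻¹)
    reagent in the reaction phase ⇌ reagent in the second phase, rate k2*([reagent in the reaction phase] - [reagent in the second phase]/K2) per volume of the first phase (partition coefficient = 2.40, kL = 0.0170 s⁻¹)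
    2 substrate → homo dimer (k = 0.00260 M⁻¹ s⁻¹)

The flask held 8.65%; dawn was best, adding 10 points, while noon added 0.11 points, reaching 8.76%. With the passing of substrate into homo dimer struck out, the answer stood at 47.8%. At ten times the time, n became 53.3, which gave 0.972% product against the computed 1.08%.

For the neighbour charged with 2.6 M substrate, a scales with the charge, so n became 21.0 and product 2.40%. The computed neighbour held 2.66%.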